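**Retrosynthetic overview**

1. The target comes from acid unmasking of its acetonide/silyl-protected lactone. That lactone is disconnected into a (Z)-iodoalkene tosylate plus CO2: ring atoms O1–C2(=O) are one CO2 molecule, and C2–C3 and O1–C6 are made together, with inversion at C6.
2. The iodoalkene tosylate comes from a homopropargylic alcohol, which comes from a C2-symmetric bis-epoxide whose two homotopic oxiranes are opened in turn by an octyl (C8'–C15') and an ethynyl (C3–C4) nucleophile.
3. The bis-epoxide comes from two-directional CO2/I2 iodocarbonation of (4R,6R)-nona-1,8-diene-4,6-diol, itself made by two-directional iridium-catalysed allylation of propane-1,3-diol.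
4. Ring order: two temporary 1,3-dioxan-2-ones (step 2), two oxiranes (step 3), one temporary 1,3-dioxane (step 4), then the 5,6-dihydro-2H-pyran-2-one (step 11), the only ring of the target.
5. Enabling feature: in the dihydropyranone ring the O1–C2(=O) unit lies between vinylic C3 (cis to C5 across C3=C4) and carbinol C6, so a (Z)-C3 anion and a C6 leaving group can be bridged by CO2. C6–O1 is also the single oxygen that breaks the C2 symmetry of the C6/C2'/C4'/C6' array (syn,anti,syn becomes anti,anti,syn), so one inversion at C6 is enough.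

Key step: step 11

Remark: locants O1, C2–C6 (ring) and C1'–C15' (side chain) of the target are used for all intermediates; in step 1 the ligand antipode is taken to be the one that delivers the (4R,6R)-diol.

**Step 1**
Reactants: 1 propane-1,3-diol; 2 allyl acetate
Product: 4 (4R,6R)-nona-1,8-diene-4,6-diol, via (3R)-hex-5-ene-1,3-diol 3 (not isolated)
Conditions: [Ir(cod)Cl]2 (5 mol%), (R)-Cl,MeO-BIPHEP (10 mol%), 4-chloro-3-nitrobenzoic acid (20 mol%), Cs2CO3 (40 mol%), allyl acetate (excess), 1,4-dioxane, 90 °C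
Reagents that add atoms: allyl acetate 2, C=CCOC(C)=O
Why: Krische allylation (iridium-catalysed transfer-hydrogenative carbonyl allylation from the alcohol oxidation level) run in two directions: each primary alcohol is dehydrogenated in situ and the transient aldehyde is allylated by the cyclometallated π-allyliridium C,O-benzoate, both carbinol centres (C2', C4') being set by the chiral bisphosphine (catalyst control), with the second allylation upgrading the enantiomeric purity of the C2-symmetric diol.

**Step 2**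
Reactants: 4 (4R,6R)-nona-1,8-diene-4,6-diol; 5 carbon dioxide; 6 iodine
Product: 8 4,4'-methylenebis[(4S,6S)-6-(iodomethyl)-1,3-dioxan-2-one], via dilithium nonadienediyl dicarbonate 7 (not isolated)
Conditions: n-BuLi (2.1 equiv), THF, −78 to 0 °C; CO2 (1 atm), 0 °C; I2 (4 equiv), −20 °C to rt
Reagents that add atoms: carbon dioxide 5, O=C=O; iodine 6, II
Why: Iodocarbonation (CO2 capture by the lithium alkoxides, then iodocyclization): each alkyl carbonate oxygen attacks the iodonium ion of its homoallylic alkene 6-exo through a chair transition state with the chain equatorial, which sets C6 and C6' syn (cis-4,6) to C2' and C4', and carbonation of both oxygens also blocks iodoetherification.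

**Step 3**
Reactants: 8 4,4'-methylenebis[(4S,6S)-6-(iodomethyl)-1,3-dioxan-2-one]
Product: 9 (2S,4S)-1,5-bis[(2S)-oxiran-2-yl]pentane-2,4-diol
Conditions: K2CO3 (3 equiv), MeOH, rt
Reagents that add atoms: none
Why: Carbonate methanolysis releases the C6 and C6' alkoxides, which close on the adjacent CH2I groups by intramolecular Williamson etherification (3-exo-tet); no stereocentre is touched, so the syn epoxy alcohol pattern is kept.

**Step 4**
Reactants: 9 (2S,4S)-1,5-bis[(2S)-oxiran-2-yl]pentane-2,4-diol; 10 2-methoxypropene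
Product: 11 (4S,6S)-2,2-dimethyl-4,6-bis{[(2S)-oxiran-2-yl]methyl}-1,3-dioxane
Conditions: 2-methoxypropene (1.5 equiv), PPTS (5 mol%), CH2Cl2, 0 °C
Reagents that add atoms: 2-methoxypropene 10, COC(C)=C
Why: Acid-catalysed acetonide formation on the anti-1,3-diol under conditions mild enough for terminal epoxides; tying C2'–O and C4'–O into one ring excludes later silyl migration and neighbouring-group attack on the epoxides or the tosylate.

**Step 5**
Reactants: 11 (4S,6S)-2,2-dimethyl-4,6-bis{[(2S)-oxiran-2-yl]methyl}-1,3-dioxane; 12 octylmagnesium bromide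
Product: 13 (2R)-1-[(4R,6S)-2,2-dimethyl-6-{[(2S)-oxiran-2-yl]methyl}-1,3-dioxan-4-yl]undecan-2-ol
Conditions: octylmagnesium bromide (0.9 equiv), CuI (10 mol%), THF, −40 to −20 °C; H2O quench
Reagents that add atoms: octylmagnesium bromide 12, CCCCCCCC[Mg]Br
Why: Copper-catalysed Grignard opening of a terminal epoxide at its CH2 terminus (SN2) attaches C8'–C15' and frees the C6' carbinol without touching its configuration; the two oxiranes are homotopic, so single opening is statistical and should be steered by keeping the Grignard reagent limiting and recycling recovered bis-epoxide.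

**Step 6**
Reactants: 13 (2R)-1-[(4R,6S)-2,2-dimethyl-6-{[(2S)-oxiran-2-yl]methyl}-1,3-dioxan-4-yl]undecan-2-ol; 14 tert-butyldimethylsilyl chloride
Product: 15 tert-butyl({(2R)-1-[(4S,6S)-2,2-dimethyl-6-{[(2S)-oxiran-2-yl]methyl}-1,3-dioxan-4-yl]undecan-2-yl}oxy)dimethylsilane
Conditions: TBSCl, imidazole, DMF, rt
Reagents that add atoms: tert-butyldimethylsilyl chloride 14, CC(C)(C)[Si](C)(C)Cl
Why: Standard imidazole-promoted silylation of a secondary alcohol, inert toward the epoxide and the acetonide.

**Step 7**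
Reactants: 15 tert-butyl({(2R)-1-[(4S,6S)-2,2-dimethyl-6-{[(2S)-oxiran-2-yl]methyl}-1,3-dioxan-4-yl]undecan-2-yl}oxy)dimethylsilane; 16 lithium acetylide–ethylenediamine complex
Product: 17 (2R)-1-[(4R,6S)-6-{(2R)-2-[(tert-butyldimethylsilyl)oxy]undecyl}-2,2-dimethyl-1,3-dioxan-4-yl]hex-5-yn-2-ol
Conditions: lithium acetylide–ethylenediamine complex (4 equiv), DMSO, rt; H2O
Reagents that add atoms: lithium acetylide–ethylenediamine complex 16, [Li]C#C.NCCN
Why: SN2 opening of the remaining terminal epoxide at CH2 by lithium acetylide (epoxide alkynylation) introduces C3–C4 and frees the C6 carbinol, whose configuration (syn to C2') dates from step 2.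

**Step 8**
Reactants: 17 (2R)-1-[(4R,6S)-6-{(2R)-2-[(tert-butyldimethylsilyl)oxy]undecyl}-2,2-dimethyl-1,3-dioxan-4-yl]hex-5-yn-2-ol; 18 4-methylbenzenesulfonyl chloride
Product: 19 (2R)-1-[(4S,6S)-6-{(2R)-2-[(tert-butyldimethylsilyl)oxy]undecyl}-2,2-dimethyl-1,3-dioxan-4-yl]hex-5-yn-2-yl 4-methylbenzenesulfonate
Conditions: TsCl, pyridine, DMAP (cat.), CH2Cl2, 0 °C to rt
Reagents that add atoms: 4-methylbenzenesulfonyl chloride 18, Cc1ccc(cc1)S(Cl)(=O)=O
Why: Sulfonylation at oxygen (retention at C6) turns the only free hydroxyl into the leaving group that the ring closure will displace; a tosylate is chosen because it has no acidic α-hydrogens toward an organolithium.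

**Step 9**
Reactants: 19 (2R)-1-[(4S,6S)-6-{(2R)-2-[(tert-butyldimethylsilyl)oxy]undecyl}-2,2-dimethyl-1,3-dioxan-4-yl]hex-5-yn-2-yl 4-methylbenzenesulfonate; 20 N-iodosuccinimide
Product: 21 (2R)-1-[(4S,6S)-6-{(2R)-2-[(tert-butyldimethylsilyl)oxy]undecyl}-2,2-dimethyl-1,3-dioxan-4-yl]-6-iodohex-5-yn-2-yl 4-methylbenzenesulfonate
Conditions: NIS, AgNO3 (10 mol%), acetone, rt, dark
Reagents that add atoms: N-iodosuccinimide 20, O=C1CCC(=O)N1I
Why: Silver-catalysed electrophilic iodination of the terminal alkyne via the silver acetylide, under neutral conditions that tosylate, acetonide and silyl ether tolerate.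

**Step 10**
Reactants: 21 (2R)-1-[(4S,6S)-6-{(2R)-2-[(tert-butyldimethylsilyl)oxy]undecyl}-2,2-dimethyl-1,3-dioxan-4-yl]-6-iodohex-5-yn-2-yl 4-methylbenzenesulfonate
Product: 22 (2R,5Z)-1-[(4S,6S)-6-{(2R)-2-[(tert-butyldimethylsilyl)oxy]undecyl}-2,2-dimethyl-1,3-dioxan-4-yl]-6-iodohex-5-en-2-yl 4-methylbenzenesulfonate
Conditions: 2-nitrobenzenesulfonohydrazide (NBSH), Et3N, THF/i-PrOH, rt
Reagents that add atoms: none
Why: Diimide reduction: diimide released from NBSH transfers H2 in a concerted syn fashion to the iodoalkyne, which fixes the Z geometry of the 1-iodoalkene, the alkenyl iodide being reduced much more slowly than the alkyne.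

**Step 11**
Reactants: 22 (2R,5Z)-1-[(4S,6S)-6-{(2R)-2-[(tert-butyldimethylsilyl)oxy]undecyl}-2,2-dimethyl-1,3-dioxan-4-yl]-6-iodohex-5-en-2-yl 4-methylbenzenesulfonate; 5 carbon dioxide
Product: 25 (6S)-6-{[(4S,6S)-6-{(2R)-2-[(tert-butyldimethylsilyl)oxy]undecyl}-2,2-dimethyl-1,3-dioxan-4-yl]methyl}-5,6-dihydro-2H-pyran-2-one, via (Z)-alkenyllithium 23 (not isolated), via lithium (Z)-enoate 24 (not isolated)
Conditions: t-BuLi (2.1 equiv), Et2O, −78 °C; CO2 (g), −78 to 0 °C; then DMF (0.01 M), 60 °C
Reagents that add atoms: carbon dioxide 5, O=C=O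
Why: Iodine–lithium exchange with retention gives (Z)-alkenyllithium 23, which adds to CO2 to forge C2–C3 and deliver lithium (Z)-enoate 24; on warming in DMF one carboxylate oxygen displaces the C6 tosylate and forges O1–C6, so the whole O1–C2(=O) unit of the ring is CO2. The closest known reaction types are the carboxylation of alkenyllithiums with retention of olefin geometry and the invertive carboxylate-displacement lactonization of sulfonate-bearing acids. The dihydropyranone closes by 6-exo-tet intramolecular O-alkylation, the cis C3=C4 bond holding the carboxylate within reach of C6. C6 is set by stereospecific SN2 inversion of the (R)-tosylate, which turns the syn C6/C2' relationship of the symmetric precursor into the anti relationship of the target, and no other centre is touched. The step needs exchange and carboxylation to outrun attack on the sulfonate and 4-exo cyclialkylation (secured at −78 °C with immediate CO2 quench), retention of the Z geometry (only the Z enoate can cyclize), and substitution to win over elimination and over intermolecular displacement by LiI (secured by the weakly basic carboxylate, the six-membered transition state and high dilution).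

**Step 12**
Reactants: 25 (6S)-6-{[(4S,6S)-6-{(2R)-2-[(tert-butyldimethylsilyl)oxy]undecyl}-2,2-dimethyl-1,3-dioxan-4-yl]methyl}-5,6-dihydro-2H-pyran-2-one
Product: 26 (6S)-6-[(2S,4R,6R)-2,4,6-trihydroxypentadecyl]-5,6-dihydro-2H-pyran-2-one
Conditions: aq. HF (48%), MeCN, 0 °C to rt
Reagents that add atoms: none
Why: Acid-mediated global deprotection (acetal hydrolysis and desilylation) of the kind routinely applied to 6-substituted 5,6-dihydropyran-2-ones; no stereocentre is involved.

**Compound list**

1 | propane-1,3-diol | OCCCO | starting material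
2 | allyl acetate | C=CCOC(C)=O | starting material
3 | (3R)-hex-5-ene-1,3-diol | OCC[C@H](O)CC=C | intermediate
4 | (4R,6R)-nona-1,8-diene-4,6-diol | C=CC[C@@H](O)C[C@H](O)CC=C | intermediate
5 | carbon dioxide | O=C=O | starting material
6 | iodine | II | starting material
7 | dilithium (4R,6R)-nona-1,8-diene-4,6-diyl dicarbonate | [Li+].[Li+].C=CC[C@@H](OC([O-])=O)C[C@H](OC([O-])=O)CC=C | intermediate
8 | 4,4'-methylenebis[(4S,6S)-6-(iodomethyl)-1,3-dioxan-2-one] | IC[C@@H]1C[C@@H](OC(=O)O1)C[C@H]2C[C@@H](CI)OC(=O)O2 | intermediate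
9 | (2S,4S)-1,5-bis[(2S)-oxiran-2-yl]pentane-2,4-diol | C1O[C@H]1C[C@@H](O)C[C@H](O)C[C@H]1CO1 | intermediate
10 | 2-methoxypropene | COC(C)=C | starting material
11 | (4S,6S)-2,2-dimethyl-4,6-bis{[(2S)-oxiran-2-yl]methyl}-1,3-dioxane | C1O[C@H]1C[C@@H]2C[C@@H](C[C@H]3CO3)OC(C)(C)O2 | intermediate
12 | octylmagnesium bromide | CCCCCCCC[Mg]Br | starting material
13 | (2R)-1-[(4R,6S)-2,2-dimethyl-6-{[(2S)-oxiran-2-yl]methyl}-1,3-dioxan-4-yl]undecan-2-ol | CCCCCCCCC[C@@H](O)C[C@@H]1C[C@@H](C[C@H]2CO2)OC(C)(C)O1 | intermediate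
14 | tert-butyldimethylsilyl chloride | CC(C)(C)[Si](C)(C)Cl | starting material
15 | tert-butyl({(2R)-1-[(4S,6S)-2,2-dimethyl-6-{[(2S)-oxiran-2-yl]methyl}-1,3-dioxan-4-yl]undecan-2-yl}oxy)dimethylsilane | CCCCCCCCC[C@@H](O[Si](C)(C)C(C)(C)C)C[C@@H]1C[C@@H](C[C@H]2CO2)OC(C)(C)O1 | intermediate
16 | lithium acetylide–ethylenediamine complex | [Li]C#C.NCCN | starting material
17 | (2R)-1-[(4R,6S)-6-{(2R)-2-[(tert-butyldimethylsilyl)oxy]undecyl}-2,2-dimethyl-1,3-dioxan-4-yl]hex-5-yn-2-ol | CCCCCCCCC[C@@H](O[Si](C)(C)C(C)(C)C)C[C@@H]1C[C@@H](C[C@H](O)CC#C)OC(C)(C)O1 | intermediate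
18 | 4-methylbenzenesulfonyl chloride | Cc1ccc(cc1)S(Cl)(=O)=O | starting material
19 | (2R)-1-[(4S,6S)-6-{(2R)-2-[(tert-butyldimethylsilyl)oxy]undecyl}-2,2-dimethyl-1,3-dioxan-4-yl]hex-5-yn-2-yl 4-methylbenzenesulfonate | CCCCCCCCC[C@@H](O[Si](C)(C)C(C)(C)C)C[C@@H]1C[C@@H](C[C@H](OS(=O)(=O)c2ccc(C)cc2)CC#C)OC(C)(C)O1 | intermediate
20 | N-iodosuccinimide | O=C1CCC(=O)N1I | starting material
21 | (2R)-1-[(4S,6S)-6-{(2R)-2-[(tert-butyldimethylsilyl)oxy]undecyl}-2,2-dimethyl-1,3-dioxan-4-yl]-6-iodohex-5-yn-2-yl 4-methylbenzenesulfonate | CCCCCCCCC[C@@H](O[Si](C)(C)C(C)(C)C)C[C@@H]1C[C@@H](C[C@H](OS(=O)(=O)c2ccc(C)cc2)CC#CI)OC(C)(C)O1 | intermediate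
22 | (2R,5Z)-1-[(4S,6S)-6-{(2R)-2-[(tert-butyldimethylsilyl)oxy]undecyl}-2,2-dimethyl-1,3-dioxan-4-yl]-6-iodohex-5-en-2-yl 4-methylbenzenesulfonate | CCCCCCCCC[C@@H](O[Si](C)(C)C(C)(C)C)C[C@@H]1C[C@@H](C[C@H](OS(=O)(=O)c2ccc(C)cc2)C/C=C\I)OC(C)(C)O1 | intermediate
23 | (Z)-alkenyllithium from 22 (lithium in place of iodine at C3, tosylate at C6 intact) | CCCCCCCCC[C@@H](O[Si](C)(C)C(C)(C)C)C[C@@H]1C[C@@H](C[C@H](OS(=O)(=O)c2ccc(C)cc2)C/C=C\[Li])OC(C)(C)O1 | intermediate
24 | lithium (2Z,5R)-enoate (carboxylate at C2, tosylate at C6 intact) | CCCCCCCCC[C@@H](O[Si](C)(C)C(C)(C)C)C[C@@H]1C[C@@H](C[C@H](OS(=O)(=O)c2ccc(C)cc2)C/C=C\C(=O)[O-])OC(C)(C)O1.[Li+] | intermediate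
25 | (6S)-6-{[(4S,6S)-6-{(2R)-2-[(tert-butyldimethylsilyl)oxy]undecyl}-2,2-dimethyl-1,3-dioxan-4-yl]methyl}-5,6-dihydro-2H-pyran-2-one | CCCCCCCCC[C@@H](O[Si](C)(C)C(C)(C)C)C[C@@H]1C[C@@H](C[C@@H]2CC=CC(=O)O2)OC(C)(C)O1 | intermediate
26 | (6S)-6-[(2S,4R,6R)-2,4,6-trihydroxypentadecyl]-5,6-dihydro-2H-pyran-2-one | CCCCCCCCC[C@@H](O)C[C@@H](O)C[C@H](O)C[C@@H]1CC=CC(=O)O1 | target

**Step count**

Total steps: 12. Longest linear sequence: 12 steps (propane-1,3-diol to the target).

**Steps most likely to fail**

Step 11: the organolithium may attack the sulfonate or close to a cyclobutene (4-exo cyclialkylation) before it is carboxylated, and the ring closure may give way to elimination. The fallback sets out from alkyne tosylate 19. Rhodium-catalysed trans-hydroboration with pinacolborane ([Rh(cod)Cl]2, P(i-Pr)3, Et3N, cyclohexane, rt) should give the (Z)-alkenyl pinacolboronate F1. Carboxylation under (IPr)CuCl catalysis (IPr = 1,3-bis(2,6-diisopropylphenyl)imidazol-2-ylidene; KOt-Bu, CO2 1 atm, THF, 70 °C) should then pass through boron-to-copper transmetalation and CO2 insertion to the potassium (Z)-enoate F2, which should close on the tosylate with inversion in the same flask. This comes back to the route at lactone 25 and needs neither 21 nor 22 nor an organolithium.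

Step 2: facial selectivity of the iodocyclization may be incomplete, and the loss is doubled because two rings form; iodoetherification by an uncarbonated alkoxide may also compete. The fallback sets out from diol 4. Double acylation (n-BuLi, then Boc2O, THF, −78 °C to rt) should give the bis(tert-butyl carbonate) F3, and IBr (toluene, −85 °C) should cyclize the neutral carbonates under kinetic control with loss of the tert-butyl groups. This comes back to the route at bis-iodocarbonate 8.

Step 10: over-reduction of the iodoalkene to the alkyl iodide, or reductive loss of iodine, may accompany the diimide reduction. The fallback sets out from iodoalkyne 21. Hydroboration with dicyclohexylborane (THF, 0 °C) should add H and B syn, boron going to the iodine-bearing carbon, to give the (Z)-(1-iodoalkenyl)dicyclohexylborane F4. Protonolysis of the C–B bond with AcOH (retention) comes back to the route at (Z)-iodoalkene 22.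

**Further compounds**

F1 | step 11 | (Z)-alkenyl pinacolboronate of tosylate 19 (Bpin at C3, cis to C5) | CCCCCCCCC[C@@H](O[Si](C)(C)C(C)(C)C)C[C@@H]1C[C@@H](C[C@H](OS(=O)(=O)c2ccc(C)cc2)C/C=C\B2OC(C)(C)C(C)(C)O2)OC(C)(C)O1
F2 | step 11 | potassium (2Z,5R)-enoate (carboxylate at C2, tosylate at C6 intact) | CCCCCCCCC[C@@H](O[Si](C)(C)C(C)(C)C)C[C@@H]1C[C@@H](C[C@H](OS(=O)(=O)c2ccc(C)cc2)C/C=C\C(=O)[O-])OC(C)(C)O1.[K+]
F3 | step 2 | di-tert-butyl (4R,6R)-nona-1,8-diene-4,6-diyl dicarbonate | C=CC[C@@H](OC(=O)OC(C)(C)C)C[C@H](OC(=O)OC(C)(C)C)CC=C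
F4 | step 10 | (Z)-(1-iodoalkenyl)dicyclohexylborane from 21 (B and I on C3, I cis to C5) | CCCCCCCCC[C@@H](O[Si](C)(C)C(C)(C)C)C[C@@H]1C[C@@H](C[C@H](OS(=O)(=O)c2ccc(C)cc2)C/C=C(\I)/B(C2CCCCC2)C2CCCCC2)OC(C)(C)O1
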